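**Strategy.** The target is disconnected at the O1–C2 bond of its dihydropyranone (chromanone C) ring. O1–C2–C3–C4(=O) is a β-aryloxy ketone whose only stereocentre, benzylic C2, sits β to the carbonyl, which is the retron of an oxa-Michael addition. The key step closes this ring last, by a catalyst-controlled 6-endo-trig addition of the phenol oxygen to an alkylidene β-ketoester. It sets C2 as S and removes the temporary tert-butyl ester at C3 in the same pot. The precursor is an open-chain 2-hydroxy-4-methoxybenzoyl alkylidene tert-butyl ester that already carries the finished 2-arylbenzofuran. It is assembled by Knoevenagel condensation of a benzofuran aldehyde (domino Sonogashira annulation) with a β-ketoester.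

Key step: step 4

Remark on the chemistry: the pseudoenantiomer of the 9-amino-9-deoxy-epi-cinchona-derived thiourea that delivers the 2S adduct is not assigned in advance. The sense is to be checked on the first run by chiroptical comparison with the 2S flavanone series; whichever pseudoenantiomer the result calls for is then used with no other change.

Step 1
Reactants: 1 4-hydroxy-3-iodobenzaldehyde; 2 1-ethynyl-4-methoxybenzene
Product: 4 2-(4-methoxyphenyl)-1-benzofuran-5-carbaldehyde, via o-alkynylphenol 3 (not isolated)
Conditions: PdCl2(PPh3)2 (2 mol%), CuI (4 mol%), Et3N, DMF (degassed), 70 °C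
Reagents that add atoms: none
Why: Domino Sonogashira coupling followed by 5-endo-dig cycloisomerisation of the ortho-alkynylphenol (Larock-type benzofuran annulation) is standard for ortho-iodophenols; the para-formyl group acidifies the phenol and speeds ring closure, and the aldehyde is inert to these conditions.

Step 2
Reactants: 5 methyl 2-hydroxy-4-methoxybenzoate; 6 tert-butyl acetate
Product: 7 tert-butyl 3-(2-hydroxy-4-methoxyphenyl)-3-oxopropanoate
Conditions: LDA (3.5 equiv), 6 (3.5 equiv), THF, −78 °C; then 5, −78 to −30 °C; cold aq. HCl
Reagents that add atoms: none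
Why: Crossed Claisen condensation of the lithium enolate of tert-butyl acetate with the salicylate ester; the excess enolate covers the phenol and the acidic product, self-condensation of the bulky enolate is slow at low temperature, and the tert-butyl ester should resist lactonisation to the 4-hydroxycoumarin on cold acidic work-up.

Step 3
Reactants: 7 tert-butyl 3-(2-hydroxy-4-methoxyphenyl)-3-oxopropanoate; 4 2-(4-methoxyphenyl)-1-benzofuran-5-carbaldehyde
Product: 8 tert-butyl (2E)-2-(2-hydroxy-4-methoxybenzoyl)-3-[2-(4-methoxyphenyl)-1-benzofuran-5-yl]prop-2-enoate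
Conditions: piperidine (10 mol%), AcOH (10 mol%), 4 Å MS, toluene, rt
Reagents that add atoms: none
Why: Knoevenagel condensation under piperidinium acetate catalysis with removal of water; the phenol is held in a hydrogen bond to the aryl ketone and the medium is only weakly basic, so it should not yet add to the new alkylidene, and the E isomer (ester trans to the benzofuranyl group, twisted aroyl cis) is expected to dominate.

Step 4
Reactants: 8 tert-butyl (2E)-2-(2-hydroxy-4-methoxybenzoyl)-3-[2-(4-methoxyphenyl)-1-benzofuran-5-yl]prop-2-enoate
Product: 10 target, via trans-3-tert-butoxycarbonylflavanone 9 (not isolated)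
Conditions: epi-quinine- or epi-quinidine-derived 3,5-bis(trifluoromethyl)phenyl thiourea (10 mol%; pseudoenantiomer selected for the 2S adduct), toluene, −25 °C; then TsOH·H2O (0.5 equiv), 80 °C
Reagents that add atoms: none
Why: The thiourea NH pair binds the 1,3-dicarbonyl unit of the alkylidene β-ketoester and lowers its LUMO, while the quinuclidine nitrogen acts as general base on the phenol, whose oxygen adds to the β-carbon (the future C2). The closest known reaction type is the bifunctional cinchona-thiourea-catalysed intramolecular oxa-Michael addition of 2-hydroxyaroyl alkylidene β-ketoesters with one-pot decarboxylation, an established asymmetric flavanone synthesis. The dihydropyranone ring O1–C2–C3–C4–C4a–C8a is closed in the 6-endo-trig mode by O1–C2 bond formation. C2 is set by the catalyst, which exposes one enantiotopic face of the β-carbon in the two-point-bound substrate; the C3 centre of 9 is epimerisable (trans, in equilibrium with its enol) and is erased when TsOH removes the tert-butyl group as isobutene and the β-keto acid loses CO2. The step needs enantioface selectivity and suppression of uncatalysed or reversible (retro-oxa-Michael) closure. The ester secures this by making the acceptor reactive at −25 °C in a non-polar, base-free medium and by giving a chelated β-ketoester adduct, and the decarboxylation is acidic rather than basic so that the para-oxygenated benzylic C2–O1 bond should stay closed.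

**Compound list**

1 | 4-hydroxy-3-iodobenzaldehyde | O=Cc1ccc(O)c(I)c1 | starting material
2 | 1-ethynyl-4-methoxybenzene (4-ethynylanisole) | C#Cc1ccc(OC)cc1 | starting material
3 | 4-hydroxy-3-[(4-methoxyphenyl)ethynyl]benzaldehyde | COc1ccc(C#Cc2cc(C=O)ccc2O)cc1 | intermediate (not isolated)
4 | 2-(4-methoxyphenyl)-1-benzofuran-5-carbaldehyde | COc1ccc(-c2cc3cc(C=O)ccc3o2)cc1 | intermediate
5 | methyl 2-hydroxy-4-methoxybenzoate | COC(=O)c1ccc(OC)cc1O | starting material
6 | tert-butyl acetate | CC(=O)OC(C)(C)C | starting material
7 | tert-butyl 3-(2-hydroxy-4-methoxyphenyl)-3-oxopropanoate | COc1ccc(C(=O)CC(=O)OC(C)(C)C)c(O)c1 | intermediate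
8 | tert-butyl (2E)-2-(2-hydroxy-4-methoxybenzoyl)-3-[2-(4-methoxyphenyl)-1-benzofuran-5-yl]prop-2-enoate | CC(C)(C)OC(=O)/C(C(=O)c1ccc(OC)cc1O)=C/c1ccc2oc(-c3ccc(OC)cc3)cc2c1 | intermediate
9 | tert-butyl (2S,3R)-7-methoxy-2-[2-(4-methoxyphenyl)-1-benzofuran-5-yl]-4-oxo-3,4-dihydro-2H-chromene-3-carboxylate (trans; in equilibrium with its enol) | COc1ccc(-c2cc3cc([C@@H]4[C@@H](C(=O)OC(C)(C)C)C(=O)c5ccc(OC)cc5O4)ccc3o2)cc1 | intermediate (not isolated)
10 | (2S)-7-methoxy-2-[2-(4-methoxyphenyl)-1-benzofuran-5-yl]-2,3-dihydro-4H-chromen-4-one | COc1ccc(-c2cc3cc([C@@H]4CC(=O)c5ccc(OC)cc5O4)ccc3o2)cc1 | target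

**Step count.** Total: 4 steps. Longest linear sequence: 3 steps (step 1 or step 2, then steps 3 and 4).

**Steps most likely to fail**

1. Step 4. The risk is erosion of enantiopurity through reversible ring opening and reclosure (retro-oxa-Michael) during the warm acidic decarboxylation, favoured by the electron-rich benzofuranyl group at C2, or insufficient facial selectivity with this large aryl group. The fallback sets out from 4 and gives up catalyst control for a separation of enantiomers. Claisen–Schmidt condensation of 4 with 2-hydroxy-4-methoxyacetophenone (CC(=O)c1ccc(OC)cc1O; KOH, EtOH, rt) should give the chalcone (E)-1-(2-hydroxy-4-methoxyphenyl)-3-[2-(4-methoxyphenyl)-1-benzofuran-5-yl]prop-2-en-1-one F1. Its oxa-Michael closure (NaOAc, EtOH, reflux) should give the racemic flavanone F2, again with the pyranone ring closed last. Preparative chromatography on a cellulose tris(3,5-dimethylphenylcarbamate) phase should then deliver 10. The mirror-image (2R)-flavanone F3 is re-equilibrated with base through F1 and recycled. The route is rejoined at 10.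

2. Step 3. The risk is uncatalysed, racemic ring closure of the free phenol onto the alkylidene during the amine-catalysed condensation, together with slow condensation of the electron-rich aldehyde. The fallback sets out from 5 and masks the phenol. Allylation (allyl bromide, K2CO3, DMF) should give methyl 4-methoxy-2-(prop-2-en-1-yloxy)benzoate F4. The Claisen condensation of step 2 on this non-acidic ester should give tert-butyl 3-[4-methoxy-2-(prop-2-en-1-yloxy)phenyl]-3-oxopropanoate F5. Its Knoevenagel condensation with 4 can then be forced (TiCl4, pyridine, THF, or heating with water removal) to the O-allyl alkylidene tert-butyl (2E)-2-[4-methoxy-2-(prop-2-en-1-yloxy)benzoyl]-3-[2-(4-methoxyphenyl)-1-benzofuran-5-yl]prop-2-enoate F6. Neutral deallylation (Pd(PPh3)4, PhSiH3, CH2Cl2, rt) should release the phenol without base. The route is rejoined at 8.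

3. Step 2. The risk is incomplete acylation because the phenoxide deactivates the ester, competing self-condensation of the enolate on warming, and lactonisation of the product to the 4-hydroxycoumarin. The fallback sets out from 5 and replaces the enolate Claisen by a decarboxylative acylation under near-neutral conditions. Benzylation (BnBr, K2CO3, acetone) should give methyl 2-(benzyloxy)-4-methoxybenzoate F7. Saponification (LiOH, THF/H2O) should give 2-(benzyloxy)-4-methoxybenzoic acid F8. Masamune–Brooks acylation (CDI, THF; then magnesium mono-tert-butyl malonate) should give tert-butyl 3-[2-(benzyloxy)-4-methoxyphenyl]-3-oxopropanoate F9. Hydrogenolysis (H2, Pd/C, EtOAc) then removes the benzyl group. The route is rejoined at 7.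

**Further compounds**

F1 | step 4 | (E)-1-(2-hydroxy-4-methoxyphenyl)-3-[2-(4-methoxyphenyl)-1-benzofuran-5-yl]prop-2-en-1-one | COc1ccc(C(=O)/C=C/c2ccc3oc(-c4ccc(OC)cc4)cc3c2)c(O)c1
F2 | step 4 | rac-7-methoxy-2-[2-(4-methoxyphenyl)-1-benzofuran-5-yl]-2,3-dihydro-4H-chromen-4-one | COc1ccc(-c2cc3cc(C4CC(=O)c5ccc(OC)cc5O4)ccc3o2)cc1
F3 | step 4 | (2R)-7-methoxy-2-[2-(4-methoxyphenyl)-1-benzofuran-5-yl]-2,3-dihydro-4H-chromen-4-one | COc1ccc(-c2cc3cc([C@H]4CC(=O)c5ccc(OC)cc5O4)ccc3o2)cc1
F4 | step 3 | methyl 4-methoxy-2-(prop-2-en-1-yloxy)benzoate | COC(=O)c1ccc(OC)cc1OCC=C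
F5 | step 3 | tert-butyl 3-[4-methoxy-2-(prop-2-en-1-yloxy)phenyl]-3-oxopropanoate | COc1ccc(C(=O)CC(=O)OC(C)(C)C)c(OCC=C)c1
F6 | step 3 | tert-butyl (2E)-2-[4-methoxy-2-(prop-2-en-1-yloxy)benzoyl]-3-[2-(4-methoxyphenyl)-1-benzofuran-5-yl]prop-2-enoate | CC(C)(C)OC(=O)/C(C(=O)c1ccc(OC)cc1OCC=C)=C/c1ccc2oc(-c3ccc(OC)cc3)cc2c1
F7 | step 2 | methyl 2-(benzyloxy)-4-methoxybenzoate | COC(=O)c1ccc(OC)cc1OCc1ccccc1
F8 | step 2 | 2-(benzyloxy)-4-methoxybenzoic acid | COc1ccc(C(=O)O)c(OCc2ccccc2)c1
F9 | step 2 | tert-butyl 3-[2-(benzyloxy)-4-methoxyphenyl]-3-oxopropanoate | COc1ccc(C(=O)CC(=O)OC(C)(C)C)c(OCc2ccccc2)c1
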